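# Total synthesis proposal for CNP0320758.1: ring B closed at C9–C10 by a Nozaki–Hiyama–Kishi reaction

## Analysis of the target

The target is a daucane-type sesquiterpenoid triester. A cyclopentane (ring A: C1–C5) and a cycloheptene (ring B: C1, C5, C6, C7, C8, C9, C10) share the C1–C5 bond; C1 carries a methyl group, C4 an isopropyl group and a free tertiary hydroxyl, the C8=C9 alkene a methyl group, C2 and C10 acetates, and C6 a 3,4-dimethoxybenzoate (veratroate). There are six stereocentres, (1R,2S,4R,5S,6S,10R). With the face of the C1 methyl called β, the ring fusion is trans (C5–H α), the C2 and C10 acetoxy groups, the C6 acyloxy group and the isopropyl group are α, and the C4 hydroxyl is β. The quaternary C1 is therefore flanked by two oxygenated carbons (C2, C10) whose oxygens are trans to its methyl group, and O4 is cis to the C5–C6 bond. Sensitive points are the tertiary carbinol at C4 (dehydration), the allylic acetate at C10 (ionisation), and the 1,3-related hydroxy/acyloxy pairs, across which acyl groups can migrate. The synthesis is hard because the stereocentres crowd around the quaternary C1, the seven-membered ring is trans-fused, and four oxygen functions must be differentiated. The strategy rests on C10: it is an allylic carbinol carbon between the quaternary C1 and the trisubstituted C8=C9 alkene of ring B, the retron of the addition of a C9 alkenyl metal to a C10 aldehyde on ring A. Cutting C9–C10 removes ring B and leaves a cyclopentane on which every other stereocentre can be set first.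

## Retrosynthetic reasoning

**Acetates (28 to 27).** The C2–O and C10–O acetyl bonds are cut first. The two acetates are the only groups that nothing earlier in the route needs, and the tertiary C4 hydroxyl does not acylate under mild conditions. The last step is then a double acetylation of triol 27 that only has to tell secondary from tertiary hydroxyls.

**Ring B (27 to 25).** The C9–C10 bond is cut. It is the one ring B bond whose formation gives both the C10 carbinol and the C8=C9 alkene in their final form, and the aldehyde that results sits on a quaternary carbon, so it cannot enolise or epimerise. The precursor is ring A aldehyde 25, which carries the C6 veratroate and the (Z)-iodoalkene. The forward reaction has to form alkenylchromium 26 in the presence of two free hydroxyls and an aryl ester, close a seven-membered ring, and add to the aldehyde face that puts O10 trans to the C1 methyl.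

**Oxidation state and protecting groups (25 to 24 to 23).** The aldehyde comes from the primary C10 alcohol of triol 24 by an oxidation selective for primary over hindered secondary hydroxyls. Triol 24 comes from 23, in which O2 and O10 are tied as an acetonide and O4 is a trimethylsilyl ether, so that one acidic step frees all three.

**C6 carbinol (23 to 21 and 22, 21 to 20).** The veratroate is cut at the acyl–O6 bond (veratroyl chloride 22) and the C6–H bond is traced to ketone 20. The reduction has to deliver hydride to the face that gives 6S. O4 is silylated so that it cannot deliver hydride itself, which would lead to the 6R epimer.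

**C6–C7 bond (20 to 19 to 17 and 3, 3 to 2 to 1).** C6 is used as an acyl anion (lithiated dithiane 18 from 17) and C7 as the electrophilic carbon of allylic bromide 3. The opposite polarity fails, because an allyl metal made from 3 would react at its iodine-bearing terminus. Bromide 3 carries the Z iodoalkene, which is set by anti-carbometalation of propargyl alcohol 1 via alcohol 2.

**C4 carbinol (17 to 16 to 15 to 14).** The C4–isopropyl bond is cut to ketone 15. The C4 oxygen of 14 is the remnant of the silyloxy group that controlled the earlier steps; after oxidation, the isopropyl nucleophile must add anti to the C5 substituent to give the β hydroxyl.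

**C2 carbinol and diol protection (14 to 13 to 12 to 11 to 10).** The acetonide of 14 is opened to triol 13, which comes from bis-silyl ether 12. The C2–H bond of 12 is traced to ketone 11, the silyl ether of ketol 10. Hydride has to enter on the β face, next to the C1 methyl, so the α substituent on C1 is made large and non-coordinating and a chiral catalyst is used.

**Ring A substituents (10 to 6 and 7).** The C5–C6 and C1–C10 bonds are cut together, as a three-component coupling on enone 6. Lithiated 1,3-dithiane 8 (from 7) adds in conjugate fashion anti to the C4 silyloxy group, and enolate 9 is hydroxymethylated anti to the new C5 substituent. One purchased stereocentre thereby sets C5 and the quaternary C1.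

**Enone (6 to 5 to 4).** The C1–methyl bond is cut to iodoenone 5, which comes from enone 4 by α-iodination; a Stille methylation joins them in the forward direction.

## Alternatives that were turned down

**Alternative 1:** Arene to cycloheptatriene by intramolecular Buchner reaction. The disconnection cuts C1–C5 and C1–C10 together and traces ring B to a benzene ring. In the forward step, rhodium-catalysed loss of nitrogen from α-diazo ketone A2 gives a carbenoid at C1, which adds across the ipso–ortho bond of the 2,6-dimethoxy-4-methylphenyl group. The cyclopropane-fused intermediate opens to cycloheptatrienone A1, so ring A closes and the arene expands to ring B in one operation.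
- For it: two rings, two C–C bonds and the quaternary C1 arise in a single step from a flat precursor, and the symmetric arene leaves no regiochemical question. On ring construction per step it is stronger than the chosen route.
- Against it: the diazo carbon carries a methyl group, so 1,2-hydride shift to an enone competes with the cycloaddition. A1 still lacks four stereocentres (C2, C5, C6, C10): C5 must be set trans to the methyl by reducing a tetrasubstituted enol ether, and two of three ring B double bonds must be removed while C8=C9 stays. Only C4 relays stereochemistry to C1.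
- Comparison: the chosen strategy needs more linear steps, but five stereocentres are fixed on a rigid cyclopentane before ring B is formed, and the closure gives the C8=C9 alkene and the C10 oxygen in final form.

**Alternative 2:** Cycloheptenone relay, ring A by carbenoid C–H insertion. Ring A is cut at C2–C3 and ring B is made first. In the forward step, the rhodium carbenoid from diazo ketone A4 inserts into a C–H bond of the (4-methoxybenzyloxy)methyl group on C1. This forms C2–C3, creates C2 and gives the trans-fused dione A3.
- For it: the ether oxygen activates the C–H bond, five-membered closure is the preferred insertion mode, and the C2 oxygen arrives protected without a carbonyl reduction. On that point it is stronger than the chosen route, which needs a reagent-controlled reduction at C2.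
- Against it: a seven-membered ring with three stereocentres (quaternary C1, C5, C6) has to be built first on a mobile ring with little to relay stereochemistry. The carbenoid can also insert into the benzylic C–H bond or form an oxonium ylide. Which diastereotopic hydrogen reacts, and so the C2 configuration, is not secured. The later isopropyl addition must distinguish the C4 ketone from the C10 enone.
- Comparison: step counts are similar, but the chosen route sets ring A from one purchased stereocentre by well-understood relay and closes ring B with a reaction that tolerates all the functionality.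

**Alternative 3:** Chromium carbene (4+3) annulation of ring B onto ring A. Ring B is cut into the carbene carbon C6 on ring A and the four-carbon unit C7–C10 (bonds C6–C7 and C1–C10). In the forward step, carbene complex A6 (zerovalent chromium) cyclopropanates the terminal alkene of silyl diene A7, forming C6–C7 and C6–C8. The cis-divinylcyclopropane then undergoes Cope rearrangement, breaking C6–C8 and forming C1–C10, to give A5.
- For it: it is convergent, the C8=C9 alkene lands in place, and C10 receives a silicon group that a Tamao–Fleming oxidation would convert into the hydroxyl with retention. On convergence and on the stereospecific origin of C10 it is stronger than the chosen route.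
- Against it: a stoichiometric chromium carbonyl complex is needed, and the face on which C1 is formed depends on a remote silyloxy group. In A5, C5 and C6 are still sp2, C2 is a ketal and C4 a secondary silyl ether, so the trans fusion, C6, C2 and the tertiary carbinol would all be made on the flexible bicycle, besides oxidising a hindered silane.
- Comparison: in the chosen route the ring-closing step leaves only an acetylation, and its one uncertain centre (C10) can be corrected by oxidation and directed reduction.

Key step: step 19

## Route

Remarks on the chemistry: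
- All intermediates carry the locants of the target skeleton (C1–C10). β is the face of ring A that carries the C1 methyl group and α the opposite face.
- (R)-4-(tert-Butyldimethylsilyloxy)cyclopent-2-en-1-one (4) is taken to be a purchasable enantiopure building block.

Step 1
Reactants: 1 propargyl alcohol (prop-2-yn-1-ol)
Product: 2 (Z)-3-iodo-2-methylprop-2-en-1-ol
Conditions: MeMgBr (2.5 equiv), CuI (10 mol%), THF, −10 °C to rt; then I2, −78 to 0 °C
Reagents that add atoms: methylmagnesium bromide C[Mg]Br; iodine II
Why: Copper-catalysed anti-carbomagnesiation of the propargylic alkoxide puts methyl on C2 and magnesium on C3 through a five-membered chelate, so iodinolysis with retention should give the Z iodide (iodine cis to CH2OH).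

Step 2
Reactants: 2 (Z)-3-iodo-2-methylprop-2-en-1-ol
Product: 3 (Z)-3-bromo-1-iodo-2-methylprop-1-ene
Conditions: CBr4, PPh3, CH2Cl2, 0 °C
Reagents that add atoms: tetrabromomethane BrC(Br)(Br)Br
Why: Appel bromination of the primary allylic alcohol under neutral conditions should leave the alkene geometry and the C–I bond untouched.

Step 3
Reactants: 4 (R)-4-(tert-butyldimethylsilyloxy)cyclopent-2-en-1-one
Product: 5 (R)-4-(tert-butyldimethylsilyloxy)-2-iodocyclopent-2-en-1-one
Conditions: I2, pyridine, CH2Cl2, 0 °C to rt
Reagents that add atoms: iodine II
Why: α-Iodination of the enone by pyridine addition, iodination of the enolate and elimination; the C4 stereocentre is not involved.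

Step 4
Reactants: 5 (R)-4-(tert-butyldimethylsilyloxy)-2-iodocyclopent-2-en-1-one
Product: 6 (R)-4-(tert-butyldimethylsilyloxy)-2-methylcyclopent-2-en-1-one
Conditions: Me4Sn, Pd2(dba)3 (2.5 mol%), AsPh3, CuI, NMP, 60 °C
Reagents that add atoms: tetramethylstannane C[Sn](C)(C)C
Why: Stille cross-coupling of the α-iodoenone with tetramethylstannane; the neutral conditions avoid β-elimination of the silyloxy group.

Step 5
Reactants: 6 (R)-4-(tert-butyldimethylsilyloxy)-2-methylcyclopent-2-en-1-one; 7 1,3-dithiane
Product: 10 ketol: 2-oxo ring A carrying 1β-methyl and 1α-hydroxymethyl and 4α-(tert-butyldimethylsilyloxy) and 5β-(1,3-dithian-2-yl) groups, via 2-lithio-1,3-dithiane 8 (not isolated), via lithium enolate 9 (not isolated)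
Conditions: 7, n-BuLi, THF, −30 °C; HMPA (2 equiv), −78 °C; 6; then CH2O (gas), −78 °C; aq. NH4Cl
Reagents that add atoms: formaldehyde C=O
Why: Three-component coupling: HMPA steers the lithiated dithiane to conjugate addition, anti to the C4 silyloxy group (sets C5), and the tetrasubstituted enolate is hydroxymethylated by an aldol reaction anti to the new C5 substituent (sets the quaternary C1 with CH2OH α).

Step 6
Reactants: 10 ketol
Product: 11 C10 tert-butyldiphenylsilyl ether of ketol 10
Conditions: t-BuPh2SiCl, imidazole, DMF, 0 °C to rt
Reagents that add atoms: tert-butyl(chloro)diphenylsilane CC(C)(C)[Si](Cl)(c1ccccc1)c1ccccc1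
Why: Silylation of the primary alcohol blocks retro-aldol loss of the hydroxymethyl group and hydroxyl-directed hydride delivery, and makes the α substituent on C1 clearly larger than the β methyl group.

Step 7
Reactants: 11 silyl ether ketone
Product: 12 (2S)-alcohol: 2α-hydroxy ring A carrying 1β-methyl and 1α-(tert-butyldiphenylsilyloxymethyl) and 4α-(tert-butyldimethylsilyloxy) and 5β-(1,3-dithian-2-yl) groups
Conditions: (R)-2-methyl-CBS-oxazaborolidine [(R)-1-methyl-3,3-diphenyltetrahydro-1H,3H-pyrrolo[1,2-c][1,3,2]oxazaborole] (0.5 equiv), catecholborane, toluene, −78 to −40 °C; non-oxidative work-up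
Reagents that add atoms: none
Why: Corey–Bakshi–Shibata reduction of an α-quaternary cyclopentanone: C1 is the large flank and the C3 methylene the small one, so the (R)-catalyst should deliver hydride to the β face and give the 2α (2S) alcohol; the bulky silyloxymethyl group on the α face biases the substrate the same way.

Step 8
Reactants: 12 (2S)-alcohol
Product: 13 triol: 5β-(1,3-dithian-2-yl)-1α-(hydroxymethyl)-1β-methylcyclopentane-2α,4α-diol
Conditions: Bu4NF, THF, rt
Reagents that add atoms: none
Why: Fluoride cleaves both silyl ethers (Si–F bond formation); the dithiane and the carbinol centres are unaffected.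

Step 9
Reactants: 13 triol
Product: 14 acetonide: O2,O10-isopropylidene acetal of 13 with free 4α-hydroxyl
Conditions: 2,2-dimethoxypropane, pyridinium p-toluenesulfonate (cat.), CH2Cl2, rt
Reagents that add atoms: 2,2-dimethoxypropane COC(C)(C)OC
Why: Thermodynamic acetalisation picks the cis-related O2/O10 pair, which forms a cis-fused 1,3-dioxane; bridging the ring 1,3-diol (O2/O4) would be strained, so the C4 hydroxyl stays free.

Step 10
Reactants: 14 acetonide alcohol
Product: 15 C4 ketone: 5β-(1,3-dithian-2-yl) O2,O10-isopropylidene ring A 4-one
Conditions: Dess–Martin periodinane, NaHCO3, CH2Cl2, 0 °C to rt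
Reagents that add atoms: none
Why: Dess–Martin oxidation of the secondary alcohol tolerates the thioacetal; the buffered, non-basic medium should not epimerise C5, whose substituent already lies on the convex β face.

Step 11
Reactants: 15 C4 ketone
Product: 16 tertiary alcohol: 4β-hydroxy-4α-isopropyl-5β-(1,3-dithian-2-yl) O2,O10-isopropylidene ring A
Conditions: i-PrMgCl, CeCl3 (dried), THF, −78 to 0 °C
Reagents that add atoms: isopropylmagnesium chloride CC(C)[Mg]Cl
Why: Organocerium 1,2-addition: the low basicity of the cerium reagent suppresses enolisation and reduction of the hindered ketone, and attack anti to the adjacent β dithianyl group on C5 should give 4α-isopropyl and 4β-OH.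

Step 12
Reactants: 16 tertiary alcohol
Product: 17 4-O-trimethylsilyl ether of 16
Conditions: 1-(trimethylsilyl)imidazole, CH2Cl2, rt to 40 °C
Reagents that add atoms: 1-(trimethylsilyl)imidazole C[Si](C)(C)n1ccnc1
Why: Neutral silylation of the hindered tertiary alcohol without touching the acetonide; the silyl ether later prevents dehydration of the β-hydroxy ketone and hydride delivery from O4.

Step 13
Reactants: 17 silyl ether; 3 (Z)-3-bromo-1-iodo-2-methylprop-1-ene
Product: 19 alkylated dithiane: 2-[(Z)-3-iodo-2-methylprop-2-en-1-yl]-1,3-dithiane bonded through its C2 (= C6) to C5 of the 4β-trimethylsilyloxy-4α-isopropyl O2,O10-isopropylidene ring A, via lithiated dithiane 18 (not isolated)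
Conditions: t-BuLi (1.05 equiv), THF–HMPA (10:1), −78 °C; then 3, −78 to −40 °C
Reagents that add atoms: none
Why: Corey–Seebach umpolung: metalation of the 2-substituted dithiane followed by SN2 alkylation with the primary allylic bromide forms C6–C7; with no alkyllithium left when 3 is added, the alkenyl iodide and its Z geometry should survive.

Step 14
Reactants: 19 alkylated dithiane
Product: 20 C6 ketone: (Z)-4-iodo-3-methylbut-3-en-1-one bonded through its C1 (= C6) to C5 of the 4β-trimethylsilyloxy-4α-isopropyl O2,O10-isopropylidene ring A
Conditions: MeI, CaCO3, MeCN–H2O (9:1), 45 °C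
Reagents that add atoms: water O
Why: Alkylative hydrolysis of the thioketal (S-methylation, then hydrolysis of the sulfonium) under carbonate buffer; the neutral medium spares the acetonide, the silyl ether, the iodoalkene and the enolisable C5.

Step 15
Reactants: 20 C6 ketone
Product: 21 (6S)-alcohol: (1S,3Z)-1-hydroxy-4-iodo-3-methylbut-3-enyl group on C5 of the 4β-trimethylsilyloxy-4α-isopropyl O2,O10-isopropylidene ring A
Conditions: (R)-2-methyl-CBS-oxazaborolidine (catalyst of step 7, 1.0 equiv), catecholborane, toluene–CH2Cl2, −78 to −30 °C
Reagents that add atoms: none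
Why: Corey–Bakshi–Shibata reduction with the ring carbon C5 as the large and the C7 methylene as the small flank, so the (R)-catalyst should give the 6S carbinol; in the Felkin–Anh sense C4 (isopropyl, silyloxy) is the largest group on C5 and lies anti to the hydride, which points to the same face.

Step 16
Reactants: 21 (6S)-alcohol; 22 veratroyl chloride (3,4-dimethoxybenzoyl chloride)
Product: 23 (6S)-veratroate: 6-O-(3,4-dimethoxybenzoyl) derivative of 21
Conditions: Et3N, 4-(dimethylamino)pyridine, CH2Cl2, rt to 40 °C
Reagents that add atoms: none
Why: Nucleophilic catalysis (acylpyridinium) acylates the only free hydroxyl with retention at C6; the silyl ether and the acetonide are inert.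

Step 17
Reactants: 23 (6S)-veratroate
Product: 24 triol: (6S)-veratroate with free 2α-hydroxyl and 4β-hydroxyl and C10 hydroxymethyl groups
Conditions: 1 M aq. HCl, THF, rt
Reagents that add atoms: none
Why: Dilute acid hydrolyses the acetonide and the trimethylsilyl ether in one operation; the aryl ester, the iodoalkene and the tertiary carbinol should be stable at room temperature.

Step 18
Reactants: 24 triol
Product: 25 ring A aldehyde: 1-formyl-1β-methyl-2α,4β-dihydroxy-4α-isopropyl ring A carrying on C5 the (1S,3Z)-1-(3,4-dimethoxybenzoyloxy)-4-iodo-3-methylbut-3-enyl group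
Conditions: TEMPO (2,2,6,6-tetramethylpiperidin-1-oxyl, 20 mol%), PhI(OAc)2, CH2Cl2, rt
Reagents that add atoms: none
Why: Oxoammonium oxidation is selective for the primary alcohol over the hindered secondary C2 hydroxyl and the tertiary C4 hydroxyl; the aldehyde has no α-hydrogen, so it can neither epimerise nor eliminate.

Step 19
Reactants: 25 ring A aldehyde
Product: 27 triol: (1R,2S,4R,5S,6S,10R)-2,10-dideacetyl target (2α,4β,10α-trihydroxy 6α-veratroate), via alkenylchromium dichloride 26 (not isolated)
Conditions: CrCl2 (8 equiv), NiCl2 (2 mol%), degassed DMSO, rt, 0.005 M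
Reagents that add atoms: none
Why: CrCl2 (divalent chromium) reduces NiCl2 to zerovalent nickel, which inserts into the C9–I bond with retention of the Z geometry; transmetalation to trivalent chromium gives alkenylchromium 26 and returns divalent nickel. The C9–Cr bond then adds to the C10 aldehyde, the intramolecular Nozaki–Hiyama–Kishi reaction, whose closest use is the closure of iodoalkenyl aldehydes to medium-ring allylic alcohols. Ring B closes in a 7-exo-trig mode at the carbonyl with the Z alkene inside the ring. C10 is controlled by the quaternary C1: the tether through C5 lets C9 approach only anti to C2, and the formyl group should turn its oxygen away from the C1 methyl towards the α hydroxyl on C2, where chromium can bridge O2 and O10, so that Felkin–Anh and chelate models both lead to the 10α (10R) alcohol. The step needs chemoselectivity for the aldehyde and tolerance of two free hydroxyls and the aryl ester, which organochromium reagents provide; the non-basic medium avoids retro-aldol cleavage of the β-hydroxy aldehyde. High dilution is used to suppress intermolecular coupling.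

Step 20
Reactants: 27 triol
Product: 28 CNP0320758.1: (1R,2S,4R,5S,6S,10R)-2,10-diacetoxy-6-(3,4-dimethoxybenzoyloxy)-4-hydroxydauc-8-ene
Conditions: Ac2O, pyridine, 4-(dimethylamino)pyridine (cat.), rt
Reagents that add atoms: acetic anhydride CC(=O)OC(C)=O
Why: Acetylation of the two secondary hydroxyls (C2, C10); the hindered tertiary C4 hydroxyl should not react under these conditions, and any acetyl migration between O2 and O10 is without consequence.

## Compound list

1 | propargyl alcohol | OCC#C | starting material
2 | (Z)-3-iodo-2-methylprop-2-en-1-ol | OC/C(C)=C\I | intermediate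
3 | (Z)-3-bromo-1-iodo-2-methylprop-1-ene | BrC/C(C)=C\I | intermediate
4 | (R)-4-(tert-butyldimethylsilyloxy)cyclopent-2-en-1-one | O=C1C[C@@H](O[Si](C)(C)C(C)(C)C)C=C1 | starting material
5 | (R)-4-(tert-butyldimethylsilyloxy)-2-iodocyclopent-2-en-1-one | O=C1C[C@@H](O[Si](C)(C)C(C)(C)C)C=C1I | intermediate
6 | (R)-4-(tert-butyldimethylsilyloxy)-2-methylcyclopent-2-en-1-one | O=C1C[C@@H](O[Si](C)(C)C(C)(C)C)C=C1C | intermediate
7 | 1,3-dithiane | C1CSCSC1 | starting material
8 | 2-lithio-1,3-dithiane | [Li]C1SCCCS1 | intermediate
9 | lithium enolate (C1=C2) of the conjugate adduct, 5β-dithianyl, 4α-OTBS | S1CCCSC1[C@H]2[C@H](O[Si](C)(C)C(C)(C)C)CC(O[Li])=C2C | intermediate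
10 | ketol: 5β-(1,3-dithian-2-yl)-1α-(hydroxymethyl)-1β-methyl-4α-(tert-butyldimethylsilyloxy)cyclopentan-2-one (target numbering) | S1CCCSC1[C@H]2[C@H](O[Si](C)(C)C(C)(C)C)CC(=O)[C@]2(C)CO | intermediate
11 | C10 tert-butyldiphenylsilyl ether of 10 | S1CCCSC1[C@H]2[C@H](O[Si](C)(C)C(C)(C)C)CC(=O)[C@]2(C)CO[Si](c3ccccc3)(c4ccccc4)C(C)(C)C | intermediate
12 | (2S)-alcohol: 2α-hydroxy, 1α-(tert-butyldiphenylsilyloxymethyl), 1β-methyl, 4α-OTBS, 5β-(1,3-dithian-2-yl) ring A | S1CCCSC1[C@H]2[C@H](O[Si](C)(C)C(C)(C)C)C[C@H](O)[C@]2(C)CO[Si](c3ccccc3)(c4ccccc4)C(C)(C)C | intermediate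
13 | triol: 5β-(1,3-dithian-2-yl)-1α-(hydroxymethyl)-1β-methylcyclopentane-2α,4α-diol | S1CCCSC1[C@H]2[C@H](O)C[C@H](O)[C@]2(C)CO | intermediate
14 | O2,O10-isopropylidene acetal of 13 (4α-OH free) | S1CCCSC1[C@H]2[C@H](O)C[C@@H]3OC(C)(C)OC[C@]23C | intermediate
15 | C4 ketone of 14 | S1CCCSC1[C@H]2C(=O)C[C@@H]3OC(C)(C)OC[C@]23C | intermediate
16 | tertiary alcohol: 4β-hydroxy-4α-isopropyl, 5β-(1,3-dithian-2-yl), O2,O10-isopropylidene ring A | S1CCCSC1[C@H]2[C@](O)(C(C)C)C[C@@H]3OC(C)(C)OC[C@]23C | intermediate
17 | 4-O-trimethylsilyl ether of 16 | S1CCCSC1[C@H]2[C@](O[Si](C)(C)C)(C(C)C)C[C@@H]3OC(C)(C)OC[C@]23C | intermediate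
18 | 2-lithio derivative of dithiane 17 (C6 carbanion) | [Li]C1(SCCCS1)[C@H]2[C@](O[Si](C)(C)C)(C(C)C)C[C@@H]3OC(C)(C)OC[C@]23C | intermediate
19 | alkylated dithiane: C6 dithiane carrying the (Z)-3-iodo-2-methylprop-2-enyl group (C7–C9) | C1(SCCCS1)(C/C(C)=C\I)[C@H]2[C@](O[Si](C)(C)C)(C(C)C)C[C@@H]3OC(C)(C)OC[C@]23C | intermediate
20 | C6 ketone: (Z)-4-iodo-3-methylbut-3-en-1-one on C5 of the protected ring A | O=C(C/C(C)=C\I)[C@H]2[C@](O[Si](C)(C)C)(C(C)C)C[C@@H]3OC(C)(C)OC[C@]23C | intermediate
21 | (6S)-alcohol of 20 | O[C@@H](C/C(C)=C\I)[C@H]2[C@](O[Si](C)(C)C)(C(C)C)C[C@@H]3OC(C)(C)OC[C@]23C | intermediate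
22 | veratroyl chloride (3,4-dimethoxybenzoyl chloride) | COc1ccc(C(Cl)=O)cc1OC | starting material
23 | (6S)-veratroate of 21 | COc1ccc(cc1OC)C(=O)O[C@@H](C/C(C)=C\I)[C@H]2[C@](O[Si](C)(C)C)(C(C)C)C[C@@H]3OC(C)(C)OC[C@]23C | intermediate
24 | triol: (6S)-veratroate with 2α-OH, 4β-OH and C10 CH2OH | COc1ccc(cc1OC)C(=O)O[C@@H](C/C(C)=C\I)[C@H]2[C@](O)(C(C)C)C[C@H](O)[C@]2(C)CO | intermediate
25 | ring A aldehyde with the C6 veratroate and the (Z)-iodoalkene side chain | COc1ccc(cc1OC)C(=O)O[C@@H](C/C(C)=C\I)[C@H]2[C@](O)(C(C)C)C[C@H](O)[C@]2(C)C=O | intermediate
26 | alkenylchromium dichloride (trivalent chromium on C9) | COc1ccc(cc1OC)C(=O)O[C@@H](C/C(C)=C\[Cr](Cl)Cl)[C@H]2[C@](O)(C(C)C)C[C@H](O)[C@]2(C)C=O | intermediate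
27 | (1R,2S,4R,5S,6S,10R)-2,10-dideacetyl target (C2, C4, C10 triol 6-veratroate) | COc1ccc(C(=O)O[C@H]2CC(C)=C[C@@H](O)[C@@]3(C)[C@@H](O)C[C@@](O)(C(C)C)[C@H]23)cc1OC | intermediate
28 | CNP0320758.1 | COc1ccc(C(=O)O[C@H]2CC(C)=C[C@@H](OC(C)=O)[C@@]3(C)[C@@H](OC(C)=O)C[C@@](O)(C(C)C)[C@H]23)cc1OC | target

## Step count and least certain steps

Total: 20 steps. Longest linear sequence: 18 steps (steps 3 to 20, from enone 4). Bromide 3 (steps 1 and 2) enters at step 13.

**Step 19 (key step).** Attack on the wrong face of the formyl group (oxygen gauche instead of anti to the C1 methyl) would give the C10 epimer; slow closure of the seven-membered ring would let protodehalogenation of the C–Cr bond or intermolecular coupling compete. Fallback, from 25 back to 27: the C10-epimeric triol F1 (alone or mixed with 27) is oxidised at the allylic position with MnO2 to enone F2. F2 is then reduced with NaBH4 in the presence of Et2BOMe (Narasaka–Prasad conditions). The C2 hydroxyl and the C10 carbonyl form a boron chelate in which the C1 methyl is equatorial, and axial hydride attack gives the 2,10-syn diol, which is 27.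

**Step 15.** Facial selectivity may erode if the hindered ketone reacts through an uncatalysed pathway, and premature loss of the trimethylsilyl group would open hydroxyl-directed delivery towards the 6R epimer. Fallback, from 20 back to 20: the epimers are separated, the 6R alcohol F3 is returned to ketone 20 by Dess–Martin oxidation, and the recycled ketone is reduced with K[s-Bu3BH], where the Felkin–Anh preference alone (C4 anti to hydride) operates.

**Step 13.** Metalation may be incomplete or the alkylation slow at C6, which is attached to a ring carbon flanked by two fully substituted carbons; surplus alkyllithium would then exchange with the alkenyl iodide. Fallback, from 14 back to 19: the order of events is reversed so that C6 is alkylated before C4 becomes quaternary. Acetonide alcohol 14 is converted into its dianion (n-BuLi, 2.2 equiv) and alkylated with 3 to give the secondary alcohol F4. Dess–Martin oxidation gives ketone F5, addition of i-PrMgCl/CeCl3 at −78 °C (too cold for iodine–magnesium exchange) gives the tertiary alcohol F6, and silylation with 1-(trimethylsilyl)imidazole gives 19.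

**Step 11.** Enolisation or β-hydride reduction of the hindered ketone by the branched organometallic may compete, and facial selectivity may fall. Fallback, from 15 back to 16: the smaller sp2 nucleophile isopropenylmagnesium bromide (no β-hydrogen, with CeCl3) gives the isopropenyl carbinol F7. Its 1,1-disubstituted alkene is then reduced with diimide (2-nitrobenzenesulfonylhydrazide, Et3N), which the thioacetal tolerates, to give 16.

**Step 5.** The lithiated dithiane may add 1,2 or transfer a proton instead of adding 1,4, and the hindered tetrasubstituted enolate may capture gaseous formaldehyde inefficiently or reversibly. Fallback, from 6 (with 7) back to 10: enolate 9 is trapped with Me3SiCl as the trimethylsilyl enol ether F8, which is isolated and hydroxymethylated in a Mukaiyama aldol reaction with aqueous formaldehyde catalysed by Sc(OTf)3 (trivalent scandium), anti to the C5 substituent, to give 10.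

## Further compounds

F1 | step 19 | C10 epimer of triol 27 (10β-hydroxy) | COc1ccc(C(=O)O[C@H]2CC(C)=C[C@H](O)[C@@]3(C)[C@@H](O)C[C@@](O)(C(C)C)[C@H]23)cc1OC
F2 | step 19 | C10 enone (8-en-10-one) with 2α-OH, 4β-OH and 6-veratroate | COc1ccc(C(=O)O[C@H]2CC(C)=CC(=O)[C@@]3(C)[C@@H](O)C[C@@](O)(C(C)C)[C@H]23)cc1OC
F3 | step 15 | (6R)-alcohol, C6 epimer of 21 | O[C@H](C/C(C)=C\I)[C@H]2[C@](O[Si](C)(C)C)(C(C)C)C[C@@H]3OC(C)(C)OC[C@]23C
F4 | step 13 | C6-alkylated dithiane with free 4α-hydroxyl (from 14) | C1(SCCCS1)(C/C(C)=C\I)[C@H]2[C@H](O)C[C@@H]3OC(C)(C)OC[C@]23C
F5 | step 13 | C4 ketone of F4 | C1(SCCCS1)(C/C(C)=C\I)[C@H]2C(=O)C[C@@H]3OC(C)(C)OC[C@]23C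
F6 | step 13 | tertiary alcohol (4β-OH, 4α-isopropyl) from F5 | C1(SCCCS1)(C/C(C)=C\I)[C@H]2[C@](O)(C(C)C)C[C@@H]3OC(C)(C)OC[C@]23C
F7 | step 11 | isopropenyl carbinol (4β-OH, 4α-isopropenyl) from 15 | S1CCCSC1[C@H]2[C@](O)(C(C)=C)C[C@@H]3OC(C)(C)OC[C@]23C
F8 | step 5 | trimethylsilyl enol ether (C1=C2) of the conjugate adduct | S1CCCSC1[C@H]2[C@H](O[Si](C)(C)C(C)(C)C)CC(O[Si](C)(C)C)=C2C
A1 | alternative 1 | 6,10-dimethoxy-8-methyl bicyclic cycloheptatrienone | COC=2C=C(C)C=C(OC)[C@@]3(C)C(=O)C[C@@](O[Si](CC)(CC)CC)(C(C)C)C=23
A2 | alternative 1 | α-diazo ketone with the 2,6-dimethoxy-4-methylphenyl group on C4 | CC(=[N+]=[N-])C(=O)C[C@@](O[Si](CC)(CC)CC)(C(C)C)c1c(OC)cc(C)cc1OC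
A3 | alternative 2 | trans-fused hydroazulene-4,10-dione with the C2 4-methoxybenzyl ether | CC(C)(C)[Si](C)(C)O[C@H]2CC(C)=CC(=O)[C@@]3(C)[C@@H](OCc4ccc(OC)cc4)CC(=O)[C@H]23
A4 | alternative 2 | cycloheptenone with the C5 diazoacetyl group and the (4-methoxybenzyloxy)methyl group on C1 | CC(C)(C)[Si](C)(C)O[C@H]1CC(C)=CC(=O)[C@@](C)(COCc2ccc(OC)cc2)[C@@H]1C(=O)C=[N+]=[N-]
A5 | alternative 3 | hydroazulene methyl enol ether with the C10 silyl group and the C8=C9 alkene | COC=2CC(C)=C[C@@H]([Si](C)(C)OC(C)C)[C@@]3(C)C4(OCCO4)C[C@H](O[Si](C)(C)C(C)(C)C)C=23
A6 | alternative 3 | pentacarbonyl[cyclopentenyl(methoxy)carbene]chromium complex (zerovalent chromium) | COC(=[Cr])C1=C(C)C2(OCCO2)C[C@@H]1O[Si](C)(C)C(C)(C)C.[C-]#[O+].[C-]#[O+].[C-]#[O+].[C-]#[O+].[C-]#[O+]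
A7 | alternative 3 | (E)-1-[isopropoxy(dimethyl)silyl]-3-methylbuta-1,3-diene | C=C(C)/C=C/[Si](C)(C)OC(C)C
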